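## Structural features

Compound 18 is a 1-aryl-1,2-dihydronaphthalene. Ring A is a 6,7-dimethoxybenzene ring fused through C4a/C8a to ring B, the six-membered carbocycle C1–C4, and a 3,4-dimethoxyphenyl group (ring C) sits on C1. Ring B carries methyl groups on C2 and C3 and one double bond, C3=C4, conjugated with ring A. There are two stereocentres and they are neighbours: C1 (R, a doubly benzylic methine) and C2 (S), with the C1 aryl group and the C2 methyl group trans; C3 is trigonal. No heteroatom remains on ring B, so every handle used to build it must be erased at the end. The fragile points are the dihydronaphthalene itself (one dehydrogenation from a naphthalene), the doubly benzylic C1–H, and the styrene-type alkene, which acid or base could move toward C2 or C1; the four aryl methyl ethers tolerate everything except strong Lewis acids. The real difficulty is to fix C1 in the absolute sense, set C2 trans to it, and place the single alkene at C3=C4 and nowhere else. The key step exploits the C2–C3 bond: it joins two carbons that each bear a methyl group, both methyls can derive from carboxyl carbons, and so C2 and C3 can be the α-carbons of two esters already tied together through C1, C8a, C4a and C4. Atom labels of 18 are used for the corresponding atoms of all intermediates.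

## Logic of the disconnections

18 ⇒ 16. One C–H bond of each methyl group (on C2 and on C3) is exchanged for a C–O bond. This makes both methyls traceable to carboxyl carbons and turns a bare hydrocarbon periphery into carbonyl-derived functionality. The forward step must replace both sulfonate groups of 17 by hydride through direct substitution, the allylic one without transposition, and must leave C1 and C2 alone.

16 ⇒ 14. The C3=C4 π bond is cut; C3 receives a C–Se bond and C4 a hydrogen. A heteroatom on C3 can be installed by enolate chemistry while C3 still carries a carboxyl group. If the elimination is run at the alcohol oxidation level, the only activated β-hydrogens are the benzylic ones on C4. The position of the alkene is thereby reduced to the position of one selenium atom. The forward step needs a syn-elimination from 15 that goes to C4 and not to C2 or the carbinol carbons.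

14 ⇒ 13. Both CH2–O units return to the carboxyl level, because the C3 carboxyl group is needed for the enolate and the C2 carboxyl group for differentiation. The forward hydride reduction must leave the C–Se bond intact.

13 ⇒ 11. The C3–Se bond is cut. In 11 the C2 carboxyl group is a free acid and the C3 carboxyl group a methyl ester. After deprotonation of the acid, the only C–H that base can still remove is C3–H, so the site of selenation is fixed by functional-group identity and not by sterics. The forward step needs clean formation of 12.

11 ⇒ 10. The acid O–H is traced back to an O–tert-butyl bond. The two carboxyl groups of 10 then differ only in their alkyl groups, and that difference costs nothing earlier because it comes from two different building blocks, 2 and 6. The forward acidolysis must not alkylate the electron-rich rings.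

10 ⇒ 8. The C2–C3 bond of ring B is cut, the key disconnection. Both carbons are ester α-carbons of like polarity, so the bond is made by oxidising the bis-enolate 9. Ring B and two stereocentres disappear, and what remains is an open-chain diester with one stereocentre. The forward step must close the ring within one molecule and put the C2 ester trans to the C1 aryl group.

8 ⇒ 7 ⇒ 5 + 6. The bond between C4a of ring A and C4 is cut at the alkene oxidation level. The C–Br bond of 5 and the terminal alkene carbon of 6 are a matched pair for palladium catalysis. The three-carbon arm is thus reduced to a commodity acrylate. The forward steps need a Heck coupling on a hindered, electron-rich bromide and a hydrogenation that spares the diarylmethine.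

5 ⇒ 3 + 4. The bond between C1 and ring C is cut. C1 is β to an ester, so it can be made by catalytic asymmetric conjugate arylation. The only stereocentre of 8 is thus traced to two achiral partners. The forward step needs enantioface control and tolerance of the C–Br bond.

3 ⇒ 1 + 2. The C1=C2 alkene of 3 is cut by carbonyl olefination. The forward step must give the (E)-enoate, which the enantioface model of the next step presupposes.

## Other disconnections considered

Alternative 1: The cut removes C4a–C8a, C5–C6 and C7–C8, so rings A and B fall away together. In the forward direction the 1,7-diyne A1 and the diborylalkyne A2 would be cotrimerised ([2+2+2], for example with CpCo(CO)2) to the tetralinol A3. Oxidation of both C–B bonds, double O-methylation and dehydration of the tertiary alcohol would then lead to 18.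
- In its favour: two rings form in one operation, C1 and C2 are set in an open chain before any ring exists, and the two boryl groups would allow variation of ring A.
- Better than the chosen plan: the alkene is introduced by dehydration, without selenium and without differentiated carboxyl groups.
- Against it here: A1 holds two adjacent stereocentres, one of them both propargylic and benzylic and therefore prone to base-induced epimerisation or allene formation, and it needs its own multi-step asymmetric synthesis. Homo-oligomerisation of A1 competes with the cross reaction. The diboryl arene has to pass through an air-sensitive dihydroxy stage. The dehydration can run in three directions (C4, C2 or the methyl group).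
- Comparison: structurally the chosen plan buys ring A ready-made and spends its effort only on ring B. Mechanistically a metallacycle-mediated cycloaddition stands against an enolate oxidation, and both are known reaction types. In step economy the preparation of A1 alone is estimated to be as long as the whole chosen route. The two plans are equal in needing no protecting groups on the aryl ethers.

Alternative 2: The cut removes C4a–C5 and C8a–C8, so ring A is grown late. The enone A4 would undergo a Diels–Alder reaction with the diene A5 to give the cis-fused adduct A6, the diene approaching anti to the aryl group. Dehydrogenation of the new ring to the dimethoxybenzene, reduction of the ketone and dehydration would complete 18.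
- In its favour: both methoxy groups of ring A arrive with the diene, and the facial course is controlled by the substrate.
- Better than the chosen plan: the ketone carbon becomes C4, so the alkene position is fixed without regiochemical questions.
- Against it here: A4 already contains three contiguous stereocentres, of which only two survive, so the stereochemical problem is moved and not solved. Cyclohexenones are weak dienophiles that call for Lewis acids, and A5 is an acid-labile bis-enol ether. The α-methyl centre can epimerise. Four hydrogens must be removed oxidatively from a molecule that, once ring A is aromatic, has a doubly benzylic C1–H and is one step from a naphthalene.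
- Comparison: structurally the chosen plan sets C1 first and lets it control C2, while this alternative needs all centres before the key step. Mechanistically a concerted cycloaddition stands against a stepwise oxidative closure. In step economy no saving is expected once the synthesis of A4 is counted. The two plans are equal in that the absolute configuration would come from one early catalytic step.

Alternative 3: The cut removes C1–C2 and C3–C4. Irradiation of the aldehyde A7 would give a hydroxy-ortho-quinodimethane, which is trapped by the crotonate A8 to give the tetralol A9, with hydroxyl, ester and aryl cis and methyl trans. β-Elimination of water would give the C3=C4 enoate, and the ester would be taken down to the methyl group.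
- In its favour: A7 is a very simple diarylmethane aldehyde, ring B and the full carbon skeleton appear in one step, and the trans relation of ester and methyl follows from the (E) geometry of A8 and a suprafacial addition.
- Better than the chosen plan: the route is clearly shorter, and the β-hydroxy ester fixes the alkene position by itself.
- Against it here: the absolute configuration would rest on a chiral Lewis acid controlling a short-lived photoenol. The two methoxy groups lower the efficiency of hydrogen abstraction by the excited aldehyde. A β-substituted acrylate is a slow trap, so reketonisation should compete. The geometry of the aryl-bearing diene terminus decides the aryl/methyl relation and is not assured.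
- Comparison: structurally both plans end with the same allylic carboxyl-to-methyl reduction and are equal there. Mechanistically a photochemical pericyclic step that sets four centres at once stands against a ground-state enolate oxidation that sets two under control of an existing centre. The alternative wins on step economy, and the chosen plan wins on confidence in the absolute configuration.

Key step: step 5

Remark: the sense of induction in step 2 is assigned from the accepted enantioface model of the rhodium–BINAP aryl complex for (E)-enoates; (R)-BINAP would be taken if the ortho-bromo substrate departed from it.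

## Route

Step 1
Reactants: 1 2-bromo-4,5-dimethoxybenzaldehyde; 2 tert-butyl (triphenylphosphoranylidene)acetate
Product: 3 tert-butyl (E)-3-(2-bromo-4,5-dimethoxyphenyl)prop-2-enoate
Conditions: toluene, 90 °C
Reagents that add atoms: none
Why: Wittig olefination with a stabilised ylide, which gives the (E)-enoate through the thermodynamically preferred oxaphosphetane; the aryl bromide and the methyl ethers are inert.

Step 2
Reactants: 3 tert-butyl (E)-3-(2-bromo-4,5-dimethoxyphenyl)prop-2-enoate; 4 3,4-dimethoxyphenylboronic acid
Product: 5 tert-butyl (3R)-3-(2-bromo-4,5-dimethoxyphenyl)-3-(3,4-dimethoxyphenyl)propanoate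
Conditions: [Rh(acac)(C2H4)2] (3 mol %), (S)-BINAP (3.3 mol %), 4 (3 equiv), dioxane/H2O 10:1, 100 °C
Reagents that add atoms: none
Why: Hayashi–Miyaura asymmetric 1,4-addition: transmetalation gives an aryl complex of monovalent rhodium, which inserts the (E)-enoate on the face left open by (S)-BINAP and so sets the benzylic centre as R; water then protonates the oxa-π-allyl rhodium. Monovalent rhodium is not expected to insert into the C–Br bond under these conditions, and the tert-butyl ester resists hydrolysis.

Step 3
Reactants: 5 tert-butyl (3R)-3-(2-bromo-4,5-dimethoxyphenyl)-3-(3,4-dimethoxyphenyl)propanoate; 6 methyl acrylate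
Product: 7 tert-butyl (3R)-3-(3,4-dimethoxyphenyl)-3-{4,5-dimethoxy-2-[(E)-3-methoxy-3-oxoprop-1-en-1-yl]phenyl}propanoate
Conditions: Pd(OAc)2 (5 mol %), P(o-tol)3 (10 mol %), Et3N, DMF, 110 °C
Reagents that add atoms: none
Why: Mizoroki–Heck reaction: zerovalent palladium formed in situ adds to the C–Br bond, and syn-insertion of the acrylate followed by syn-β-hydride elimination gives the (E)-cinnamate. The stereocentre has no hydrogen that Et3N can remove and is not touched.

Step 4
Reactants: 7 tert-butyl (3R)-3-(3,4-dimethoxyphenyl)-3-{4,5-dimethoxy-2-[(E)-3-methoxy-3-oxoprop-1-en-1-yl]phenyl}propanoate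
Product: 8 tert-butyl (3R)-3-(3,4-dimethoxyphenyl)-3-[4,5-dimethoxy-2-(3-methoxy-3-oxopropyl)phenyl]propanoate
Conditions: H2 (1 atm), 10% Pd/C, EtOAc, rt
Reagents that add atoms: none
Why: Heterogeneous hydrogenation saturates only the conjugated C=C; the diarylmethine C–H, the aryl ethers and both esters are stable at ambient pressure and temperature.

Step 5
Reactants: 8 tert-butyl (3R)-3-(3,4-dimethoxyphenyl)-3-[4,5-dimethoxy-2-(3-methoxy-3-oxopropyl)phenyl]propanoate
Product: 10 2-tert-butyl 3-methyl (1R,2S,3S)-1-(3,4-dimethoxyphenyl)-6,7-dimethoxy-1,2,3,4-tetrahydronaphthalene-2,3-dicarboxylate, via dilithium bis-enolate 9 (not isolated)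
Conditions: LiN(iPr)2 (2.3 equiv), THF, −78 °C, slow addition of 8 (final 0.02 M); then anhydrous CuBr2 (2.4 equiv), −78 °C → 0 °C
Reagents that add atoms: none
Why: Two equivalents of LiN(iPr)2 convert 8 into the bis(lithium enolate) 9; CuBr2 (divalent copper) takes one electron from one enolate to give an α-ester radical (or its α-bromo ester equivalent), this carbon is captured by the carbon of the second enolate, and a second CuBr2 oxidises the resulting ester ketyl, leaving neutral 10 and CuBr (monovalent copper). The closest known reaction type is the copper-dihalide or iodine oxidation of ester dienolates to succinates, including its intramolecular form that gives cyclic trans-1,2-diesters. Ring B closes in a 6-exo-trig mode, one α-carbon adding to the enolate C=C of the other, which stays outside the new ring. C2 is controlled by allylic 1,3-strain across C1–C2: C1–H lies in the plane of the C2 enolate, the tether through ring A can reach only one face, and the tert-butyl ester ends up trans to the C1 aryl group. C3 is controlled by the chair-like transition state, in which its ester is pseudo-equatorial and anti to the C2 ester (2,3-trans); this centre is planarised later, so its configuration is not critical. The all-trans isomer, with three equatorial groups, is also the thermodynamically preferred one, so the kinetic and the equilibrium preference point the same way. The step needs ring closure to win over intermolecular coupling and over Claisen or Dieckmann condensation; the ortho-disposed arms, high dilution, slow addition of 8 to excess base at −78 °C and the poorly electrophilic tert-butyl ester secure this. C1 has no acidic hydrogen under these conditions and keeps its configuration.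

Step 6
Reactants: 10 2-tert-butyl 3-methyl (1R,2S,3S)-1-(3,4-dimethoxyphenyl)-6,7-dimethoxy-1,2,3,4-tetrahydronaphthalene-2,3-dicarboxylate
Product: 11 (1R,2S,3S)-1-(3,4-dimethoxyphenyl)-6,7-dimethoxy-3-(methoxycarbonyl)-1,2,3,4-tetrahydronaphthalene-2-carboxylic acid
Conditions: CF3CO2H/CH2Cl2 1:4, Et3SiH (2.5 equiv), 0 °C → rt
Reagents that add atoms: none
Why: Acidolysis of the tert-butyl ester by alkyl–oxygen cleavage, which leaves the methyl ester untouched; Et3SiH reduces the tert-butyl cation before it can alkylate the dimethoxyarenes. Ester and acid α-centres do not enolise under these conditions, so C2 and C3 are retained.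

Step 7
Reactants: 11 (1R,2S,3S)-1-(3,4-dimethoxyphenyl)-6,7-dimethoxy-3-(methoxycarbonyl)-1,2,3,4-tetrahydronaphthalene-2-carboxylic acid
Product: 13 (1R,2R)-1-(3,4-dimethoxyphenyl)-6,7-dimethoxy-3-(methoxycarbonyl)-3-(phenylselanyl)-1,2,3,4-tetrahydronaphthalene-2-carboxylic acid (C3 configuration open), via dilithium carboxylate enolate 12 (not isolated)
Conditions: LiN(iPr)2 (2.2 equiv), THF, −78 °C; PhSeBr (1.2 equiv), −78 °C; aq. HCl work-up
Reagents that add atoms: benzeneselenenyl bromide, Br[Se]c1ccccc1
Why: Half-ester dianion chemistry followed by α-selenenylation of an ester enolate: the first equivalent of base makes the carboxylate, whose α-hydrogen at C2 is then far too weakly acidic to be removed at −78 °C, so the second equivalent can only deprotonate C3–H next to the methyl ester. The new C3 centre may form as either epimer because it is destroyed in step 9; C2 is untouched (its descriptor changes from S to R only because selenium raises the priority of C3).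

Step 8
Reactants: 13 (1R,2R)-1-(3,4-dimethoxyphenyl)-6,7-dimethoxy-3-(methoxycarbonyl)-3-(phenylselanyl)-1,2,3,4-tetrahydronaphthalene-2-carboxylic acid
Product: 14 [(1R,2R)-1-(3,4-dimethoxyphenyl)-6,7-dimethoxy-3-(phenylselanyl)-1,2,3,4-tetrahydronaphthalene-2,3-diyl]dimethanol
Conditions: LiAlH4 (4 equiv), THF, 0 °C → rt
Reagents that add atoms: none
Why: Hydride reduction of a carboxylic acid and an ester to primary alcohols; reduction of α-seleno esters to β-hydroxy selenides is established, and the alkyl aryl selenide is not cleaved by hydride.

Step 9
Reactants: 14 [(1R,2R)-1-(3,4-dimethoxyphenyl)-6,7-dimethoxy-3-(phenylselanyl)-1,2,3,4-tetrahydronaphthalene-2,3-diyl]dimethanol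
Product: 16 [(1R,2S)-1-(3,4-dimethoxyphenyl)-6,7-dimethoxy-1,2-dihydronaphthalene-2,3-diyl]dimethanol, via selenoxide 15 (not isolated)
Conditions: mCPBA (1.05 equiv), CH2Cl2, −78 °C; then iPr2NH (3 equiv), −78 °C → rt
Reagents that add atoms: none
Why: Selenoxide syn-elimination: the peracid oxidises selenium selectively at −78 °C, and on warming the selenoxide abstracts a benzylic C4–H to give the styrene-conjugated C3=C4 alkene. Elimination toward a carbinol carbon is known to be disfavoured, and elimination toward the unactivated C2–H would give a non-conjugated tetrasubstituted alkene; the amine traps PhSeOH so that it does not add back.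

Step 10
Reactants: 16 [(1R,2S)-1-(3,4-dimethoxyphenyl)-6,7-dimethoxy-1,2-dihydronaphthalene-2,3-diyl]dimethanol
Product: 18 (1R,2S)-1-(3,4-dimethoxyphenyl)-6,7-dimethoxy-2,3-dimethyl-1,2-dihydronaphthalene, via bis(methanesulfonate) 17 (not isolated)
Conditions: Ms2O (3 equiv), Et3N (4 equiv), THF, −20 °C; then LiEt3BH (8 equiv), −20 °C → rt
Reagents that add atoms: none
Why: Sulfonylation of both primary alcohols followed by SN2 displacement with hydride. Direct attack at the primary allylic carbon is expected because the SN2′ path would take the alkene out of conjugation with ring A, and the labile allylic sulfonate is reduced in the same flask without isolation; C1 and C2 are not involved.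

## Compound list

1 | 2-bromo-4,5-dimethoxybenzaldehyde | COc1cc(Br)c(C=O)cc1OC | starting material
2 | tert-butyl (triphenylphosphoranylidene)acetate | CC(C)(C)OC(=O)C=P(c1ccccc1)(c1ccccc1)c1ccccc1 | starting material
3 | tert-butyl (E)-3-(2-bromo-4,5-dimethoxyphenyl)prop-2-enoate | CC(C)(C)OC(=O)/C=C/c1cc(OC)c(OC)cc1Br | intermediate
4 | 3,4-dimethoxyphenylboronic acid | OB(O)c1ccc(OC)c(OC)c1 | starting material
5 | tert-butyl (3R)-3-(2-bromo-4,5-dimethoxyphenyl)-3-(3,4-dimethoxyphenyl)propanoate | CC(C)(C)OC(=O)C[C@H](c1ccc(OC)c(OC)c1)c1cc(OC)c(OC)cc1Br | intermediate
6 | methyl acrylate | C=CC(=O)OC | starting material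
7 | tert-butyl (3R)-3-(3,4-dimethoxyphenyl)-3-{4,5-dimethoxy-2-[(E)-3-methoxy-3-oxoprop-1-en-1-yl]phenyl}propanoate | COC(=O)/C=C/c1cc(OC)c(OC)cc1[C@H](CC(=O)OC(C)(C)C)c1ccc(OC)c(OC)c1 | intermediate
8 | tert-butyl (3R)-3-(3,4-dimethoxyphenyl)-3-[4,5-dimethoxy-2-(3-methoxy-3-oxopropyl)phenyl]propanoate | COC(=O)CCc1cc(OC)c(OC)cc1[C@H](CC(=O)OC(C)(C)C)c1ccc(OC)c(OC)c1 | intermediate
9 | dilithium bis-enolate of 8 (enolate geometries open) | COC(O[Li])=CCc1cc(OC)c(OC)cc1[C@H](C=C(O[Li])OC(C)(C)C)c1ccc(OC)c(OC)c1 | intermediate
10 | 2-tert-butyl 3-methyl (1R,2S,3S)-1-(3,4-dimethoxyphenyl)-6,7-dimethoxy-1,2,3,4-tetrahydronaphthalene-2,3-dicarboxylate | COc1ccc([C@@H]2c3cc(OC)c(OC)cc3C[C@H](C(=O)OC)[C@H]2C(=O)OC(C)(C)C)cc1OC | intermediate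
11 | (1R,2S,3S)-1-(3,4-dimethoxyphenyl)-6,7-dimethoxy-3-(methoxycarbonyl)-1,2,3,4-tetrahydronaphthalene-2-carboxylic acid | COc1ccc([C@@H]2c3cc(OC)c(OC)cc3C[C@H](C(=O)OC)[C@H]2C(=O)O)cc1OC | intermediate
12 | dilithium salt of 11: C2 carboxylate and C3 ester enolate (enolate geometry open) | COc1ccc([C@@H]2c3cc(OC)c(OC)cc3CC(=C(O[Li])OC)[C@H]2C(=O)O[Li])cc1OC | intermediate
13 | (1R,2R)-1-(3,4-dimethoxyphenyl)-6,7-dimethoxy-3-(methoxycarbonyl)-3-(phenylselanyl)-1,2,3,4-tetrahydronaphthalene-2-carboxylic acid (C3 configuration open) | COc1ccc([C@@H]2c3cc(OC)c(OC)cc3CC([Se]c3ccccc3)(C(=O)OC)[C@H]2C(=O)O)cc1OC | intermediate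
14 | [(1R,2R)-1-(3,4-dimethoxyphenyl)-6,7-dimethoxy-3-(phenylselanyl)-1,2,3,4-tetrahydronaphthalene-2,3-diyl]dimethanol (C3 configuration open) | COc1ccc([C@@H]2c3cc(OC)c(OC)cc3CC([Se]c3ccccc3)(CO)[C@H]2CO)cc1OC | intermediate
15 | Se-oxide of 14 (C3 and Se configurations open) | COc1ccc([C@@H]2c3cc(OC)c(OC)cc3CC([Se](=O)c3ccccc3)(CO)[C@H]2CO)cc1OC | intermediate
16 | [(1R,2S)-1-(3,4-dimethoxyphenyl)-6,7-dimethoxy-1,2-dihydronaphthalene-2,3-diyl]dimethanol | COc1ccc([C@@H]2c3cc(OC)c(OC)cc3C=C(CO)[C@H]2CO)cc1OC | intermediate
17 | [(1R,2S)-1-(3,4-dimethoxyphenyl)-6,7-dimethoxy-1,2-dihydronaphthalene-2,3-diyl]bis(methylene) dimethanesulfonate | COc1ccc([C@@H]2c3cc(OC)c(OC)cc3C=C(COS(C)(=O)=O)[C@H]2COS(C)(=O)=O)cc1OC | intermediate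
18 | (1R,2S)-1-(3,4-dimethoxyphenyl)-6,7-dimethoxy-2,3-dimethyl-1,2-dihydronaphthalene | COc1ccc([C@@H]2c3cc(OC)c(OC)cc3C=C(C)[C@H]2C)cc1OC | target

## Step count and least certain steps

Total step count: 10. Longest linear sequence: 10 steps (1 → 18); the other starting materials 2, 4 and 6 enter directly.

Step 5 (key step). The most likely failure is incomplete double enolisation followed by Claisen-type condensation, or oxidation running between molecules to give oligomers in place of ring closure. A lesser risk is incomplete selection of the 1,2-trans isomer, which a base equilibration (DBU, toluene) should correct because the all-trans isomer is the stable one. Fallback: set out from 8 and separate enolisation from oxidation. LiN(iPr)2 (2.3 equiv) and Me3SiCl in THF at −78 °C give the bis(trimethylsilyl ketene acetal) F1, a neutral species that cannot undergo Claisen condensation. TiCl4 in CH2Cl2 at −78 °C, the established oxidant for coupling ketene silyl acetals to succinates, then joins the two acetal carbons and comes back to the route at 10; the tert-butyl ester is expected to survive at that temperature.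

Step 2. The most likely failure is slow insertion of the ortho-substituted enoate with its bulky ester, so that protodeboronation of 4 outruns addition, or loss of enantioface discrimination caused by the ortho-bromine. Fallback: auxiliary-controlled conjugate addition, setting out from 3.
- CF3CO2H in CH2Cl2 gives (E)-3-(2-bromo-4,5-dimethoxyphenyl)prop-2-enoic acid F2.
- Pivaloyl chloride, Et3N, LiCl and (4S)-4-phenyl-1,3-oxazolidin-2-one give the N-enoyl oxazolidinone F3.
- 3,4-(MeO)2C6H3MgBr with CuBr·SMe2 in THF at −40 °C is expected to add to the magnesium-chelated s-cis enoyl unit on the face opposite the phenyl group and give the (3R) adduct F4.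
- LiOH/H2O2 in THF/H2O at 0 °C releases (3R)-3-(2-bromo-4,5-dimethoxyphenyl)-3-(3,4-dimethoxyphenyl)propanoic acid F5 and the auxiliary.
- tert-Butyl 2,2,2-trichloroacetimidate with catalytic BF3·OEt2 comes back to the route at 5.

Step 9. The most likely failure is over-oxidation at selenium followed by displacement by a neighbouring hydroxyl group (cyclic ether formation), or re-addition of PhSeOH to the new electron-rich alkene. Fallback: eliminate before the hydroxyl groups exist, setting out from 13. NaIO4 and NaHCO3 in MeOH/H2O (0 °C → rt) give the selenoxide F6 as its carboxylate salt, in which C2–H is deactivated. Syn-elimination toward C4 gives (1R,2S)-1-(3,4-dimethoxyphenyl)-6,7-dimethoxy-3-(methoxycarbonyl)-1,2-dihydronaphthalene-2-carboxylic acid F7. AlH3 (from LiAlH4 and AlCl3, Et2O/THF, 0 °C) reduces acid and conjugated ester by 1,2-addition and comes back to the route at 16.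

Step 10. The most likely failure is hydride delivery with allylic transposition (SN2′), base-induced elimination of the homoallylic sulfonate, or loss of the labile allylic sulfonate before reduction. Fallback: change from polar substitution to radical-chain reduction, setting out from 16. CBr4 and PPh3 in CH2Cl2 at 0 °C (Appel reaction) give (1R,2S)-2,3-bis(bromomethyl)-1-(3,4-dimethoxyphenyl)-6,7-dimethoxy-1,2-dihydronaphthalene F8. Bu3SnH with catalytic AIBN in toluene at 80 °C replaces both bromines by hydrogen; the allylic radical is expected to take hydrogen at its primary terminus, which keeps the alkene conjugated with ring A, and the sequence comes back to the route at 18.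

## Further compounds

F1 | step 5 | [(3R)-1-tert-butoxy-3-(3,4-dimethoxyphenyl)-3-{4,5-dimethoxy-2-[3-methoxy-3-(trimethylsilyloxy)prop-2-en-1-yl]phenyl}prop-1-en-1-yl]oxy(trimethyl)silane, the bis(trimethylsilyl ketene acetal) of 8 (enol ether geometries open) | COC(O[Si](C)(C)C)=CCc1cc(OC)c(OC)cc1[C@H](C=C(O[Si](C)(C)C)OC(C)(C)C)c1ccc(OC)c(OC)c1
F2 | step 2 | (E)-3-(2-bromo-4,5-dimethoxyphenyl)prop-2-enoic acid | OC(=O)/C=C/c1cc(OC)c(OC)cc1Br
F3 | step 2 | (4S)-3-[(E)-3-(2-bromo-4,5-dimethoxyphenyl)prop-2-enoyl]-4-phenyl-1,3-oxazolidin-2-one | O=C1OC[C@H](c2ccccc2)N1C(=O)/C=C/c1cc(OC)c(OC)cc1Br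
F4 | step 2 | (4S)-3-[(3R)-3-(2-bromo-4,5-dimethoxyphenyl)-3-(3,4-dimethoxyphenyl)propanoyl]-4-phenyl-1,3-oxazolidin-2-one | O=C1OC[C@H](c2ccccc2)N1C(=O)C[C@H](c1ccc(OC)c(OC)c1)c1cc(OC)c(OC)cc1Br
F5 | step 2 | (3R)-3-(2-bromo-4,5-dimethoxyphenyl)-3-(3,4-dimethoxyphenyl)propanoic acid | OC(=O)C[C@H](c1ccc(OC)c(OC)c1)c1cc(OC)c(OC)cc1Br
F6 | step 9 | Se-oxide of 13 (C3 and Se configurations open) | COc1ccc([C@@H]2c3cc(OC)c(OC)cc3CC([Se](=O)c3ccccc3)(C(=O)OC)[C@H]2C(=O)O)cc1OC
F7 | step 9 | (1R,2S)-1-(3,4-dimethoxyphenyl)-6,7-dimethoxy-3-(methoxycarbonyl)-1,2-dihydronaphthalene-2-carboxylic acid | COc1ccc([C@@H]2c3cc(OC)c(OC)cc3C=C(C(=O)OC)[C@H]2C(=O)O)cc1OC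
F8 | step 10 | (1R,2S)-2,3-bis(bromomethyl)-1-(3,4-dimethoxyphenyl)-6,7-dimethoxy-1,2-dihydronaphthalene | COc1ccc([C@@H]2c3cc(OC)c(OC)cc3C=C(CBr)[C@H]2CBr)cc1OC
A1 | alternative 1 | (3S,4S)-3-(3,4-dimethoxyphenyl)-4,5-dimethylocta-1,7-diyn-5-ol (C5 configuration open) | COc1ccc([C@H](C#C)[C@H](C)C(C)(O)CC#C)cc1OC
A2 | alternative 1 | 1,2-bis(4,4,5,5-tetramethyl-1,3,2-dioxaborolan-2-yl)ethyne | CC1(C)OB(C#CB2OC(C)(C)C(C)(C)O2)OC1(C)C
A3 | alternative 1 | (3S,4R)-4-(3,4-dimethoxyphenyl)-2,3-dimethyl-6,7-bis(4,4,5,5-tetramethyl-1,3,2-dioxaborolan-2-yl)-1,2,3,4-tetrahydronaphthalen-2-ol (C2 configuration open) | COc1ccc([C@@H]2c3cc(B4OC(C)(C)C(C)(C)O4)c(B4OC(C)(C)C(C)(C)O4)cc3CC(C)(O)[C@H]2C)cc1OC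
A4 | alternative 2 | (4R,5S,6R)-4-(3,4-dimethoxyphenyl)-5,6-dimethylcyclohex-2-en-1-one | O=C1C=C[C@@H](c2ccc(OC)c(OC)c2)[C@H](C)[C@H]1C
A5 | alternative 2 | 2,3-dimethoxybuta-1,3-diene | C=C(OC)C(=C)OC
A6 | alternative 2 | (2R,3S,4S,4aR,8aR)-4-(3,4-dimethoxyphenyl)-6,7-dimethoxy-2,3-dimethyl-3,4,4a,5,8,8a-hexahydronaphthalen-1(2H)-one (cis-fused, new ring anti to the aryl group) | COC1=C(OC)C[C@@H]2[C@@H](c3ccc(OC)c(OC)c3)[C@H](C)[C@@H](C)C(=O)[C@@H]2C1
A7 | alternative 3 | 2-(3,4-dimethoxybenzyl)-4,5-dimethoxybenzaldehyde | COc1ccc(Cc2cc(OC)c(OC)cc2C=O)cc1OC
A8 | alternative 3 | methyl (E)-but-2-enoate | C/C=C/C(=O)OC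
A9 | alternative 3 | methyl (1R,2R,3S,4R)-4-(3,4-dimethoxyphenyl)-1-hydroxy-6,7-dimethoxy-3-methyl-1,2,3,4-tetrahydronaphthalene-2-carboxylate | COc1ccc([C@@H]2c3cc(OC)c(OC)cc3[C@H](O)[C@H](C(=O)OC)[C@H]2C)cc1OC
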